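## Retrosynthetic overview

1. The side chain is cut at C2–C3: a Ni–H hydroalkylation joins tridec-12-en-2-one (9) to an iodoethyl lactone. That lactone is unmasked from a cis-fused γ/δ-bis-lactone, whose δ-lactone locks the 2,3-cis relationship and hides both the CO2H and the CH2CH2–X handle.
2. The 4-methyl group comes from enolate methylation of the bis-lactone, anti to the ring-fusion bond.
3. The γ-lactone comes from Baeyer–Villiger ring expansion of a cis-fused cyclobutanone (1,2-shift of the ring-fusion carbon to oxygen, with retention).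
4. The cyclobutanone comes from a desymmetrising intramolecular α-alkylation of 2-iodoethyl 3-oxocyclobutanecarboxylate (new step), which sets both ring-fusion stereocentres.
5. Ring order: cyclobutanone (bought) → δ-lactone (step 2) → γ-lactone by ring expansion (step 3) → δ-lactone opened (step 6).

Assumption: the sense of induction in step 2 must be found by experiment; the enantiomer of α-methylproline that gives the (1S,6S) ketone is used.

## Route

Step 1
Reactants: 1 3-oxocyclobutane-1-carboxylic acid; 2 2-iodoethan-1-ol
Product: 3 2-iodoethyl 3-oxocyclobutane-1-carboxylate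
Conditions: DCC (1.1 equiv), DMAP (5 mol %), CH2Cl2, 0 °C → rt
Reagents that add atoms: none
Why: Steglich esterification of the acid with the primary alcohol under neutral conditions leaves the strained ketone and the primary iodide untouched; no stereocentre is formed.

Step 2
Reactants: 3 2-iodoethyl 3-oxocyclobutane-1-carboxylate
Product: 4 (1S,6S)-3-oxabicyclo[4.2.0]octane-2,7-dione
Conditions: α-methylproline (20 mol %, its enantiomer chosen for (1S,6S)-4), Et3N (1.1 equiv), CHCl3, −20 °C → rt
Reagents that add atoms: none
Why: Proposed new method: the amino acid forms rapidly interconverting enamines toward either enantiotopic α-carbon of the prochiral cyclobutanone, only the face syn to the ester arm can reach the CH2–I carbon (6-enolexo-exo-tet SN2) so closure is necessarily cis-fused, and the catalyst's carboxylate/ammonium unit, which assists iodide departure on one enamine face, selects which α-carbon is alkylated and so fixes both stereocentres as (1S,6S) under Curtin–Hammett control (later enolisation cannot erode this because the cis-fusion is kept); the closest known reaction types are proline-type amine-catalysed intramolecular α-alkylation of ω-halo aldehydes, Stork enamine alkylation and amine-catalysed desymmetrising aldol reactions of 3-substituted cyclobutanones.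

Step 3
Reactants: 4 (1S,6S)-3-oxabicyclo[4.2.0]octane-2,7-dione
Product: 5 (1S,6S)-3,7-dioxabicyclo[4.3.0]nonane-2,8-dione
Conditions: mCPBA (1.3 equiv), CH2Cl2, 0 °C → rt
Reagents that add atoms: meta-chloroperoxybenzoic acid, OOC(=O)c1cccc(Cl)c1
Why: Baeyer–Villiger oxidation: the Criegee adduct of the strained ketone collapses by 1,2-shift of the more substituted ring-fusion carbon C6 from carbon to oxygen with retention, expanding the four-membered ring to the γ-lactone and placing the new C–O bond cis to the carbonyl arm, while the δ-lactone is inert to peracid.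

Step 4
Reactants: 5 (1S,6S)-3,7-dioxabicyclo[4.3.0]nonane-2,8-dione
Product: 6 (1S,6S,9S)-9-methyl-3,7-dioxabicyclo[4.3.0]nonane-2,8-dione
Conditions: LiHMDS (1.05 equiv), THF, −78 °C; MeI (3 equiv), −78 → −40 °C
Reagents that add atoms: iodomethane, CI
Why: Lactone enolate alkylation: kinetic deprotonation takes the unhindered CH2 of the γ-lactone rather than the ring-fusion methine, and MeI enters anti to the vicinal C1–C2 bond on the convex face of the cis-fused bicycle, setting C9 as S (methyl trans to the future carboxyl).

Step 5
Reactants: 7 octa-1,7-diene (4 equiv); 8 5-bromopentan-2-one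
Product: 9 tridec-12-en-2-one
Conditions: NiBr2·diglyme (10 mol %), 4,4′-di-tert-butyl-2,2′-bipyridine (12 mol %), NaI (20 mol %), (EtO)2MeSiH (2 equiv), Na2CO3 (2 equiv), DMA, 30 °C
Reagents that add atoms: none
Why: Nickel hydride-catalysed anti-Markovnikov reductive hydroalkylation: Ni–H adds to one terminal alkene of the excess diene to give the primary alkylnickel, which captures the alkyl radical from the halide, with the ketone tolerated and the excess diene suppressing double coupling.

Step 6
Reactants: 6 (1S,6S,9S)-9-methyl-3,7-dioxabicyclo[4.3.0]nonane-2,8-dione; 9 tridec-12-en-2-one (1.5 equiv)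
Product: 12 (2S,3S,4S)-4-methyl-5-oxo-2-(14-oxopentadecyl)oxolane-3-carboxylic acid, via iodoethyl lactone TMS ester 10 (not isolated), via target TMS ester 11 (not isolated)
Conditions: TMSI (1.1 equiv), CH2Cl2, rt → 40 °C, evaporate; then 9, NiBr2·diglyme (10 mol %), 4,4′-di-tert-butyl-2,2′-bipyridine (12 mol %), (EtO)2MeSiH (2.5 equiv), Na2CO3 (2 equiv), DMA, 30 °C; 1 M HCl work-up
Reagents that add atoms: none
Why: Iodotrimethylsilane lactone cleavage (O-silylation, then SN2 attack of iodide on the O-alkyl carbon) is far faster at the primary OCH2 of the δ-lactone than at the hindered secondary carbon of the γ-lactone and leaves the acid masked as its silyl ester so that it cannot re-close on the iodide, after which Ni–H anti-Markovnikov hydroalkylation of 9 forms the side-chain C2–C3 bond without touching the three stereocentres and acidic work-up frees the acid.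

## Compound list

1 | 3-oxocyclobutane-1-carboxylic acid | O=C1CC(C1)C(=O)O | starting material
2 | 2-iodoethan-1-ol | OCCI | starting material
3 | 2-iodoethyl 3-oxocyclobutane-1-carboxylate | O=C1CC(C1)C(=O)OCCI | intermediate
4 | (1S,6S)-3-oxabicyclo[4.2.0]octane-2,7-dione (cis-fused cyclobutanone/δ-lactone; ketone next to the ring-fusion carbon that carries the CH2CH2O arm) | O1CC[C@@H]2C(=O)C[C@@H]2C1=O | intermediate
5 | (1S,6S)-3,7-dioxabicyclo[4.3.0]nonane-2,8-dione (cis-fused γ-lactone/δ-lactone) | O1CC[C@@H]2OC(=O)C[C@@H]2C1=O | intermediate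
6 | (1S,6S,9S)-9-methyl-3,7-dioxabicyclo[4.3.0]nonane-2,8-dione (methyl trans to the C1–C2 bond) | O1CC[C@@H]2OC(=O)[C@@H](C)[C@@H]2C1=O | intermediate
7 | octa-1,7-diene | C=CCCCCC=C | starting material
8 | 5-bromopentan-2-one | CC(=O)CCCBr | starting material
9 | tridec-12-en-2-one | CC(=O)CCCCCCCCCC=C | intermediate
10 | trimethylsilyl (2S,3S,4S)-2-(2-iodoethyl)-4-methyl-5-oxooxolane-3-carboxylate | ICC[C@@H]1OC(=O)[C@@H](C)[C@@H]1C(=O)O[Si](C)(C)C | intermediate
11 | trimethylsilyl (2S,3S,4S)-4-methyl-5-oxo-2-(14-oxopentadecyl)oxolane-3-carboxylate | CC(=O)CCCCCCCCCCCCC[C@@H]1OC(=O)[C@@H](C)[C@@H]1C(=O)O[Si](C)(C)C | intermediate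
12 | (2S,3S,4S)-4-methyl-5-oxo-2-(14-oxopentadecyl)oxolane-3-carboxylic acid (2,3-cis, 3,4-trans) | CC(=O)CCCCCCCCCCCCC[C@@H]1OC(=O)[C@@H](C)[C@@H]1C(=O)O | target

## Step count and risks

Total steps: 6. Longest linear sequence: 5 (steps 1, 2, 3, 4, 6); step 5 is a one-step side branch.

Most likely to fail:

**Step 2 (new reaction).** The risks are slow C-alkylation by a ketone enamine, N-alkylation of the catalyst, and low enantioselectivity. The fallback uses known chemistry and sets out from 3. The lithium enolate of 3 (LiHMDS, THF–DMPU, −78 → 0 °C, high dilution) is closed by ordinary intramolecular enolate alkylation to racemic cis-3-oxabicyclo[4.2.0]octane-2,7-dione F1. The enantiomers are then separated in the ring expansion itself by a kinetic-resolution Baeyer–Villiger oxidation (chiral Sc(III)–N,N′-dioxide/H2O2 or a Baeyer–Villiger monooxygenase, catalyst classes known to discriminate the enantiomers of ring-fused cyclobutanones), run to about half conversion. The fast enantiomer gives the bis-lactone directly and the slow (1R,6R)-3-oxabicyclo[4.2.0]octane-2,7-dione F2 is removed by chromatography. The fallback comes back to the route at 5, at the cost of at most 50 % yield.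

**Step 4 (methylation of the bis-lactone).** The risk is competing deprotonation of the ring-fusion methine α to the δ-lactone, followed by β-elimination of the γ-lactone oxygen. The fallback sets out from 5 and moves the methylation to the monocyclic acid, where the carboxylate protects that position.
- 5 is opened with TMSI to the trimethylsilyl iodoethyl ester F3 and coupled in the same flask, under the step-6 Ni–H conditions, with an excess of diene 7. This gives the trimethylsilyl decenyl ester F4 and, after work-up, (2S,3S)-2-(dec-9-en-1-yl)-5-oxooxolane-3-carboxylic acid F5.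
- The dianion of F5 (NaHMDS 2.2 equiv, THF, −78 °C; MeI) is methylated trans to the carboxylate, the standard protocol for this lactone-acid family, to give (2S,3S,4S)-2-(dec-9-en-1-yl)-4-methyl-5-oxooxolane-3-carboxylic acid F6.
- Cross-metathesis of F6 with hept-6-en-2-one F7 (Grubbs II, CH2Cl2, 40 °C) gives (2S,3S,4S)-4-methyl-5-oxo-2-[(9E)-14-oxopentadec-9-en-1-yl]oxolane-3-carboxylic acid F8 (mainly E).
- Hydrogenation (H2, Pd/C, EtOAc) comes back to the route at 12.

**Step 6 (telescoped lactone opening and coupling).** The risk is loss of the silyl ester under the basic coupling conditions, after which the carboxylate re-closes on the iodide and returns 6. The fallback sets out from 6 and replaces the transient silyl ester by an isolable methyl ester.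
- TMSCl/NaI in MeCN at 60 °C followed by water gives, through 10, (2S,3S,4S)-2-(2-iodoethyl)-4-methyl-5-oxooxolane-3-carboxylic acid F9, which is stable as the free acid.
- TMSCHN2 in MeOH–toluene gives methyl (2S,3S,4S)-2-(2-iodoethyl)-4-methyl-5-oxooxolane-3-carboxylate F10.
- Ni–H hydroalkylation of 9 with F10 (catalyst system of step 5) gives methyl (2S,3S,4S)-4-methyl-5-oxo-2-(14-oxopentadecyl)oxolane-3-carboxylate F11.
- Acid hydrolysis (6 M HCl, dioxane, 80 °C; the γ-lactone re-closes under acid) comes back to the route at 12.

## Further compounds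

F1 | step 2 | rac-cis-3-oxabicyclo[4.2.0]octane-2,7-dione (1:1 mixture of 4 and its enantiomer) | O1CC[C@@H]2C(=O)C[C@@H]2C1=O.O1CC[C@H]2C(=O)C[C@H]2C1=O
F2 | step 2 | (1R,6R)-3-oxabicyclo[4.2.0]octane-2,7-dione | O1CC[C@H]2C(=O)C[C@H]2C1=O
F3 | step 4 | trimethylsilyl (2S,3S)-2-(2-iodoethyl)-5-oxooxolane-3-carboxylate | ICC[C@@H]1OC(=O)C[C@@H]1C(=O)O[Si](C)(C)C
F4 | step 4 | trimethylsilyl (2S,3S)-2-(dec-9-en-1-yl)-5-oxooxolane-3-carboxylate | C=CCCCCCCCC[C@@H]1OC(=O)C[C@@H]1C(=O)O[Si](C)(C)C
F5 | step 4 | (2S,3S)-2-(dec-9-en-1-yl)-5-oxooxolane-3-carboxylic acid | C=CCCCCCCCC[C@@H]1OC(=O)C[C@@H]1C(=O)O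
F6 | step 4 | (2S,3S,4S)-2-(dec-9-en-1-yl)-4-methyl-5-oxooxolane-3-carboxylic acid | C=CCCCCCCCC[C@@H]1OC(=O)[C@@H](C)[C@@H]1C(=O)O
F7 | step 4 | hept-6-en-2-one | CC(=O)CCCC=C
F8 | step 4 | (2S,3S,4S)-4-methyl-5-oxo-2-[(9E)-14-oxopentadec-9-en-1-yl]oxolane-3-carboxylic acid | CC(=O)CCC/C=C/CCCCCCCC[C@@H]1OC(=O)[C@@H](C)[C@@H]1C(=O)O
F9 | step 6 | (2S,3S,4S)-2-(2-iodoethyl)-4-methyl-5-oxooxolane-3-carboxylic acid | ICC[C@@H]1OC(=O)[C@@H](C)[C@@H]1C(=O)O
F10 | step 6 | methyl (2S,3S,4S)-2-(2-iodoethyl)-4-methyl-5-oxooxolane-3-carboxylate | ICC[C@@H]1OC(=O)[C@@H](C)[C@@H]1C(=O)OC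
F11 | step 6 | methyl (2S,3S,4S)-4-methyl-5-oxo-2-(14-oxopentadecyl)oxolane-3-carboxylate | CC(=O)CCCCCCCCCCCCC[C@@H]1OC(=O)[C@@H](C)[C@@H]1C(=O)OC
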